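**Plan**

- Retrosynthesis: C1 is removed as formaldehyde (bonds C1–N and C1–C8a, Pictet–Spengler). The isoquinoline benzene ring is then cut at C4a–C8a, C6–C7, C8–C8a and C5–C6, the C4a=C5 alkene of the precursor by olefination, and C4–C4a by alkylation.
- Enabling feature: ring C4a/C5/C6/C7/C8/C8a has oxygen on C6 and C8 (meta), hydrogen on C7 between them and the naphthyl on C5 beside C6. A vinylketene and an alkoxyalkyne give exactly this pattern, and methoxyethyne brings C7 and C8 with the C8 methoxy group already in place.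
- Forward order: the naphthalene first (Stobbe condensation, acylative ring closure), then C5–C4a by Horner–Wadsworth–Emmons olefination of the naphthaldehyde (C5 is the aldehyde carbon, so no aryl–aryl coupling is needed), diazo transfer, benzannulation, and last the nitrogen ring.
- Stereochemistry: C3 (S) comes from the commercial L-alaninol-derived cyclic sulfamidate, opened at its CH2 carbon; the stereocentre is never a reacting centre afterwards.

Key step: step 14

Remark: the biaryl axis C5–C1' carries no descriptor in the target structure, so it is treated as undefined and only C3 is controlled.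

**Route**

Step 1
Reactants: 1 2-bromo-5-methoxybenzaldehyde; 2 diethyl succinate
Product: 3 (E)-4-(2-bromo-5-methoxyphenyl)-3-(ethoxycarbonyl)but-3-enoic acid
Conditions: KOtBu, t-BuOH, reflux; then aq. HCl
Reagents that add atoms: none
Why: Stobbe condensation, in which the succinate enolate adds to the aldehyde, lactonises and opens by elimination to the half-ester, favouring the E isomer with the aryl group cis to CH2CO2H as the ring closure requires.

Step 2
Reactants: 3 (E)-4-(2-bromo-5-methoxyphenyl)-3-(ethoxycarbonyl)but-3-enoic acid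
Product: 4 ethyl 4-acetoxy-8-bromo-5-methoxynaphthalene-2-carboxylate
Conditions: Ac2O, NaOAc, reflux
Reagents that add atoms: acetic anhydride CC(=O)OC(C)=O
Why: Intramolecular Friedel–Crafts acylation through the mixed anhydride followed by enolisation and O-acetylation; bromine blocks the other ortho position, so closure must occur ortho to the methoxy group and fixes the 4,5-dioxygenation pattern.

Step 3
Reactants: 4 ethyl 4-acetoxy-8-bromo-5-methoxynaphthalene-2-carboxylate
Product: 5 5-bromo-3-(hydroxymethyl)-8-methoxynaphthalen-1-ol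
Conditions: LiAlH4, THF, 0 °C; then dil. aq. HCl
Reagents that add atoms: none
Why: Hydride reduction of the ethyl ester to the primary alcohol with simultaneous reductive cleavage of the aryl acetate; the aryl bromide is expected to survive at 0 °C.

Step 4
Reactants: 5 5-bromo-3-(hydroxymethyl)-8-methoxynaphthalen-1-ol
Product: 6 (8-bromo-4,5-dimethoxynaphthalen-2-yl)methanol
Conditions: MeI, K2CO3, acetone, reflux
Reagents that add atoms: iodomethane CI
Why: Williamson O-methylation in which K2CO3 deprotonates only the naphthol, so the benzylic alcohol stays free.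

Step 5
Reactants: 6 (8-bromo-4,5-dimethoxynaphthalen-2-yl)methanol
Product: 7 1-bromo-7-(bromomethyl)-4,5-dimethoxynaphthalene
Conditions: PBr3, CH2Cl2, 0 °C
Reagents that add atoms: phosphorus tribromide BrP(Br)Br
Why: Conversion of a primary benzylic alcohol into the bromide through its phosphite ester (SN2), a standard activation before deoxygenation.

Step 6
Reactants: 7 1-bromo-7-(bromomethyl)-4,5-dimethoxynaphthalene
Product: 8 1-bromo-4,5-dimethoxy-7-methylnaphthalene
Conditions: LiBHEt3, THF, 0 °C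
Reagents that add atoms: none
Why: SN2 hydride displacement of the benzylic bromide; the aryl bromide is inert to the borohydride at this temperature.

Step 7
Reactants: 8 1-bromo-4,5-dimethoxy-7-methylnaphthalene
Product: 9 4,5-dimethoxy-7-methylnaphthalene-1-carbaldehyde
Conditions: n-BuLi, THF, −78 °C; DMF; then aq. HCl
Reagents that add atoms: N,N-dimethylformamide CN(C)C=O
Why: Bromine–lithium exchange and formylation of the aryllithium with DMF (Bouveault-type aldehyde synthesis) place the future C5 carbon exactly where the bromine was.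

Step 8
Reactants: 10 diethyl {2-[methoxy(methyl)amino]-2-oxoethyl}phosphonate; 11 tert-butyl (4S)-4-methyl-1,2,3-oxathiazolidine-3-carboxylate 2,2-dioxide
Product: 13 diethyl {(4S)-4-[(tert-butoxycarbonyl)amino]-1-[methoxy(methyl)amino]-1-oxopentan-2-yl}phosphonate (C2 epimers), via N-sulfamate sodium salt 12 (not isolated)
Conditions: NaH, THF/DMF, 0 °C to rt; then 1 M aq. HCl, rt
Reagents that add atoms: none
Why: C-alkylation of the stabilised phosphonate carbanion by SN2 opening of the cyclic sulfamidate at its O–CH2 carbon (forms C4–C4a), then mild acid hydrolysis of the N-sulfate with the Boc group retained; the stereocentre is adjacent to the reacting carbon and is not touched.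

Step 9
Reactants: 13 diethyl {(4S)-4-[(tert-butoxycarbonyl)amino]-1-[methoxy(methyl)amino]-1-oxopentan-2-yl}phosphonate; 9 4,5-dimethoxy-7-methylnaphthalene-1-carbaldehyde
Product: 14 tert-butyl {(2S,4E)-5-(4,5-dimethoxy-7-methylnaphthalen-1-yl)-4-[methoxy(methyl)carbamoyl]pent-4-en-2-yl}carbamate
Conditions: LiCl, DBU, MeCN, rt to 40 °C
Reagents that add atoms: none
Why: Horner–Wadsworth–Emmons olefination under the mild LiCl/amine-base variant, which leaves the carbamate N–H alone and should place the aryl group trans to the carboxamide (E) under thermodynamic control of the oxaphosphetane pathway.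

Step 10
Reactants: 14 tert-butyl {(2S,4E)-5-(4,5-dimethoxy-7-methylnaphthalen-1-yl)-4-[methoxy(methyl)carbamoyl]pent-4-en-2-yl}carbamate
Product: 15 tert-butyl [(2S,4E)-4-acetyl-5-(4,5-dimethoxy-7-methylnaphthalen-1-yl)pent-4-en-2-yl]carbamate
Conditions: MeMgBr (3 equiv), THF, −20 to 0 °C; aq. NH4Cl
Reagents that add atoms: methylmagnesium bromide C[Mg]Br
Why: Weinreb ketone synthesis, in which the chelated tetrahedral intermediate prevents over-addition and the carbamate N–H only consumes one equivalent of Grignard reagent; the new methyl carbon is the future C8a.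

Step 11
Reactants: 15 tert-butyl [(2S,4E)-4-acetyl-5-(4,5-dimethoxy-7-methylnaphthalen-1-yl)pent-4-en-2-yl]carbamate
Product: 16 di-tert-butyl N-[(2S,4E)-4-acetyl-5-(4,5-dimethoxy-7-methylnaphthalen-1-yl)pent-4-en-2-yl]imidodicarbonate
Conditions: Boc2O, DMAP, MeCN, rt
Reagents that add atoms: di-tert-butyl dicarbonate CC(C)(C)OC(=O)OC(=O)OC(C)(C)C
Why: DMAP-catalysed N-acylation of the carbamate to the imidodicarbonate removes the last N–H, which would otherwise consume base in the diazo transfer and could trap the ketene of the key step intramolecularly.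

Step 12
Reactants: 16 di-tert-butyl N-[(2S,4E)-4-acetyl-5-(4,5-dimethoxy-7-methylnaphthalen-1-yl)pent-4-en-2-yl]imidodicarbonate
Product: 18 di-tert-butyl N-[(2S,4E)-4-(diazoacetyl)-5-(4,5-dimethoxy-7-methylnaphthalen-1-yl)pent-4-en-2-yl]imidodicarbonate, via trifluoroacetyl ketone 17 (not isolated)
Conditions: LiN(SiMe3)2, THF, −78 °C; CF3CO2CH2CF3; cold dil. aq. HCl; then MsN3, Et3N, H2O, MeCN, rt
Reagents that add atoms: methanesulfonyl azide CS(=O)(=O)N=[N+]=[N-]; 2,2,2-trifluoroethyl trifluoroacetate O=C(OCC(F)(F)F)C(F)(F)F (its trifluoroacetyl group is carried by 17 only)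
Why: Detrifluoroacetylative diazo transfer (kinetic enolisation of the only enolisable position, Claisen trifluoroacetylation, then Regitz-type diazo transfer with loss of the trifluoroacetyl group), the established way to α'-diazo enones that avoids diazomethane and its cycloaddition to the conjugated alkene.

Step 13
Reactants: 19 2-chloro-1,1-dimethoxyethane
Product: 21 methoxyethyne, via sodium methoxyethynide 20 (not isolated)
Conditions: NaNH2 (3 equiv), liq. NH3, −33 °C; then cold aq. NaCl; distilled into cold ClCH2CH2Cl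
Reagents that add atoms: none
Why: Twofold base-induced elimination (methanol and HCl) from the α-chloro acetal gives the alkynyl ether as its sodium acetylide, which is protonated on aqueous quench, the classical preparation of 1-alkoxyalkynes.

Step 14
Reactants: 18 di-tert-butyl N-[(2S,4E)-4-(diazoacetyl)-5-(4,5-dimethoxy-7-methylnaphthalen-1-yl)pent-4-en-2-yl]imidodicarbonate; 21 methoxyethyne
Product: 24 di-tert-butyl N-{(2S)-1-[3-hydroxy-5-methoxy-2-(4,5-dimethoxy-7-methylnaphthalen-1-yl)phenyl]propan-2-yl}imidodicarbonate, via vinylketene 22 (not isolated), via 3-methoxy-4-vinylcyclobutenone 23 (not isolated)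
Conditions: hν (300 nm, Pyrex), 21 (3 equiv), ClCH2CH2Cl, 10 °C; argon purge of excess 21; then 80 °C
Reagents that add atoms: none
Why: Danheiser benzannulation in its photochemical Wolff form: light expels N2 from 18 and the alkenyl group migrates with its E geometry intact to give vinylketene 22 (C4a–C8a). A polarity-matched [2+2] cycloaddition joins the electrophilic ketene carbonyl carbon to the nucleophilic CH terminus of 21 (C6–C7) and the ketene α-carbon to the oxygen-bearing alkyne carbon (C8–C8a), closing the four-membered ring of 23. On warming, 23 opens by 4π electrocyclic cleavage to a dienylketene, which closes the benzene ring by thermal 6π electrocyclisation (C5–C6) and tautomerises to phenol 24; the closest known reaction type is the benzannulation of α,β-unsaturated α'-diazo ketones with alkoxy- and siloxyalkynes. No stereocentre is formed, and C3 lies two saturated carbons away from the reacting π system, so it passes through unchanged. The regiochemistry needed (C8 methoxy meta to the C6 hydroxyl, naphthyl ortho to it) follows from the ketene/ynol ether polarity; the chemoselectivity needed (capture of the ketene by the alkyne, not by nitrogen or by the naphthalene ring) is secured by the N–H-free bis-Boc nitrogen, by the E alkene that holds the ketene trans to the naphthyl group, and by the excess of alkyne.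

Step 15
Reactants: 24 di-tert-butyl N-{(2S)-1-[3-hydroxy-5-methoxy-2-(4,5-dimethoxy-7-methylnaphthalen-1-yl)phenyl]propan-2-yl}imidodicarbonate
Product: 25 di-tert-butyl N-{(2S)-1-[3,5-dimethoxy-2-(4,5-dimethoxy-7-methylnaphthalen-1-yl)phenyl]propan-2-yl}imidodicarbonate
Conditions: MeI, K2CO3, DMF, rt
Reagents that add atoms: iodomethane CI
Why: Williamson O-methylation of the single phenol; the imidodicarbonate is stable to carbonate base.

Step 16
Reactants: 25 di-tert-butyl N-{(2S)-1-[3,5-dimethoxy-2-(4,5-dimethoxy-7-methylnaphthalen-1-yl)phenyl]propan-2-yl}imidodicarbonate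
Product: 26 (2S)-1-[3,5-dimethoxy-2-(4,5-dimethoxy-7-methylnaphthalen-1-yl)phenyl]propan-2-amine
Conditions: HCl (4 M in dioxane), rt; then aq. NaOH
Reagents that add atoms: none
Why: Acidolysis of both tert-butyl carbamate groups (loss of 2-methylpropene and CO2) frees the primary amine without touching the aryl methyl ethers or C3.

Step 17
Reactants: 26 (2S)-1-[3,5-dimethoxy-2-(4,5-dimethoxy-7-methylnaphthalen-1-yl)phenyl]propan-2-amine
Product: 28 (3S)-6,8-dimethoxy-5-(4,5-dimethoxy-7-methylnaphthalen-1-yl)-3-methyl-1,2,3,4-tetrahydroisoquinoline, via N-methylidene amine 27 (not isolated)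
Conditions: (CH2O)n (1.1 equiv), CF3CO2H, CH2Cl2, 0 °C to rt; aq. NaHCO3
Reagents that add atoms: formaldehyde C=O
Why: Pictet–Spengler reaction, a 6-endo cyclisation of the iminium ion onto C8a, the only free position ortho to the side chain and activated ortho and para by the two methoxy groups; C3 is not involved and stays S.

**Compound list**

1 | 2-bromo-5-methoxybenzaldehyde | COc1ccc(Br)c(C=O)c1 | starting material
2 | diethyl succinate | CCOC(=O)CCC(=O)OCC | starting material
3 | (E)-4-(2-bromo-5-methoxyphenyl)-3-(ethoxycarbonyl)but-3-enoic acid | CCOC(=O)/C(CC(=O)O)=C/c1cc(OC)ccc1Br | intermediate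
4 | ethyl 4-acetoxy-8-bromo-5-methoxynaphthalene-2-carboxylate | CCOC(=O)c1cc(OC(C)=O)c2c(OC)ccc(Br)c2c1 | intermediate
5 | 5-bromo-3-(hydroxymethyl)-8-methoxynaphthalen-1-ol | OCc1cc(O)c2c(OC)ccc(Br)c2c1 | intermediate
6 | (8-bromo-4,5-dimethoxynaphthalen-2-yl)methanol | OCc1cc(OC)c2c(OC)ccc(Br)c2c1 | intermediate
7 | 1-bromo-7-(bromomethyl)-4,5-dimethoxynaphthalene | BrCc1cc(OC)c2c(OC)ccc(Br)c2c1 | intermediate
8 | 1-bromo-4,5-dimethoxy-7-methylnaphthalene | Cc1cc(OC)c2c(OC)ccc(Br)c2c1 | intermediate
9 | 4,5-dimethoxy-7-methylnaphthalene-1-carbaldehyde | Cc1cc(OC)c2c(OC)ccc(C=O)c2c1 | intermediate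
10 | diethyl {2-[methoxy(methyl)amino]-2-oxoethyl}phosphonate | CCOP(=O)(CC(=O)N(C)OC)OCC | starting material
11 | tert-butyl (4S)-4-methyl-1,2,3-oxathiazolidine-3-carboxylate 2,2-dioxide (cyclic sulfamidate of N-Boc-L-alaninol) | C[C@H]1COS(=O)(=O)N1C(=O)OC(C)(C)C | starting material
12 | sodium N-(tert-butoxycarbonyl)-N-{(2S)-4-(diethoxyphosphoryl)-5-[methoxy(methyl)amino]-5-oxopentan-2-yl}sulfamate | CCOP(=O)(OCC)C(C[C@H](C)N(C(=O)OC(C)(C)C)S(=O)(=O)[O-])C(=O)N(C)OC.[Na+] | intermediate
13 | diethyl {(4S)-4-[(tert-butoxycarbonyl)amino]-1-[methoxy(methyl)amino]-1-oxopentan-2-yl}phosphonate (C2 epimers) | CCOP(=O)(OCC)C(C[C@H](C)NC(=O)OC(C)(C)C)C(=O)N(C)OC | intermediate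
14 | tert-butyl {(2S,4E)-5-(4,5-dimethoxy-7-methylnaphthalen-1-yl)-4-[methoxy(methyl)carbamoyl]pent-4-en-2-yl}carbamate | CON(C)C(=O)/C(C[C@H](C)NC(=O)OC(C)(C)C)=C/c1ccc(OC)c2c(OC)cc(C)cc12 | intermediate
15 | tert-butyl [(2S,4E)-4-acetyl-5-(4,5-dimethoxy-7-methylnaphthalen-1-yl)pent-4-en-2-yl]carbamate | CC(=O)/C(C[C@H](C)NC(=O)OC(C)(C)C)=C/c1ccc(OC)c2c(OC)cc(C)cc12 | intermediate
16 | di-tert-butyl N-[(2S,4E)-4-acetyl-5-(4,5-dimethoxy-7-methylnaphthalen-1-yl)pent-4-en-2-yl]imidodicarbonate | CC(=O)/C(C[C@H](C)N(C(=O)OC(C)(C)C)C(=O)OC(C)(C)C)=C/c1ccc(OC)c2c(OC)cc(C)cc12 | intermediate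
17 | di-tert-butyl N-[(2S,4E)-5-(4,5-dimethoxy-7-methylnaphthalen-1-yl)-4-(4,4,4-trifluoro-3-oxobutanoyl)pent-4-en-2-yl]imidodicarbonate | O=C(CC(=O)/C(C[C@H](C)N(C(=O)OC(C)(C)C)C(=O)OC(C)(C)C)=C/c1ccc(OC)c2c(OC)cc(C)cc12)C(F)(F)F | intermediate
18 | di-tert-butyl N-[(2S,4E)-4-(diazoacetyl)-5-(4,5-dimethoxy-7-methylnaphthalen-1-yl)pent-4-en-2-yl]imidodicarbonate, i.e. (E)-1-diazo-3-[(2S)-2-(di-Boc-amino)propyl]-4-(4,5-dimethoxy-7-methylnaphthalen-1-yl)but-3-en-2-one | [N-]=[N+]=CC(=O)/C(C[C@H](C)N(C(=O)OC(C)(C)C)C(=O)OC(C)(C)C)=C/c1ccc(OC)c2c(OC)cc(C)cc12 | intermediate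
19 | 2-chloro-1,1-dimethoxyethane | COC(CCl)OC | starting material
20 | sodium methoxyethynide | COC#[C-].[Na+] | intermediate
21 | methoxyethyne | COC#C | intermediate
22 | di-tert-butyl N-[(2S,4E)-5-(4,5-dimethoxy-7-methylnaphthalen-1-yl)-4-(2-oxoethenyl)pent-4-en-2-yl]imidodicarbonate (vinylketene) | O=C=C/C(C[C@H](C)N(C(=O)OC(C)(C)C)C(=O)OC(C)(C)C)=C/c1ccc(OC)c2c(OC)cc(C)cc12 | intermediate
23 | di-tert-butyl N-[(2S,4E)-5-(4,5-dimethoxy-7-methylnaphthalen-1-yl)-4-(2-methoxy-4-oxocyclobut-2-en-1-yl)pent-4-en-2-yl]imidodicarbonate (both ring epimers) | COC1=CC(=O)C1/C(C[C@H](C)N(C(=O)OC(C)(C)C)C(=O)OC(C)(C)C)=C/c1ccc(OC)c2c(OC)cc(C)cc12 | intermediate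
24 | di-tert-butyl N-{(2S)-1-[3-hydroxy-5-methoxy-2-(4,5-dimethoxy-7-methylnaphthalen-1-yl)phenyl]propan-2-yl}imidodicarbonate | C[C@@H](Cc1cc(OC)cc(O)c1-c1ccc(OC)c2c(OC)cc(C)cc12)N(C(=O)OC(C)(C)C)C(=O)OC(C)(C)C | intermediate
25 | di-tert-butyl N-{(2S)-1-[3,5-dimethoxy-2-(4,5-dimethoxy-7-methylnaphthalen-1-yl)phenyl]propan-2-yl}imidodicarbonate | C[C@@H](Cc1cc(OC)cc(OC)c1-c1ccc(OC)c2c(OC)cc(C)cc12)N(C(=O)OC(C)(C)C)C(=O)OC(C)(C)C | intermediate
26 | (2S)-1-[3,5-dimethoxy-2-(4,5-dimethoxy-7-methylnaphthalen-1-yl)phenyl]propan-2-amine | C[C@@H](Cc1cc(OC)cc(OC)c1-c1ccc(OC)c2c(OC)cc(C)cc12)N | intermediate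
27 | (2S)-1-[3,5-dimethoxy-2-(4,5-dimethoxy-7-methylnaphthalen-1-yl)phenyl]-N-methylidenepropan-2-amine (reacts as its iminium ion) | C=N[C@@H](C)Cc1cc(OC)cc(OC)c1-c1ccc(OC)c2c(OC)cc(C)cc12 | intermediate
28 | (3S)-6,8-dimethoxy-5-(4,5-dimethoxy-7-methylnaphthalen-1-yl)-3-methyl-1,2,3,4-tetrahydroisoquinoline | COc1cc(OC)c(-c2ccc(OC)c3c(OC)cc(C)cc23)c2c1CN[C@@H](C)C2 | target

**Step count**

Total steps: 17. Longest linear sequence: 15 steps (steps 1–7, 9–12, 14–17); steps 8 and 13 are one-step side branches.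

**Steps most likely to fail, with fallbacks**

1. Step 14. Under irradiation the aryl-conjugated alkene may isomerise, after which the ketene can close onto the naphthalene ring. The electron-rich naphthalene may also divert the excited state away from the Wolff rearrangement, and the volatile ynol ether may oligomerise. The fallback gives up the ring construction and makes the biaryl bond by cross-coupling; it sets out from 8 and 11 and rejoins the route at 26. Bromide 8 is lithiated (n-BuLi, −78 °C) and borylated with B(OiPr)3 to (4,5-dimethoxy-7-methylnaphthalen-1-yl)boronic acid F1. Sulfamidate 11 is opened with commercial 3,5-dimethoxyphenylmagnesium chloride and catalytic CuI to the N-sulfamate chloromagnesium salt F2, which mild aqueous acid hydrolyses to tert-butyl [(2S)-1-(3,5-dimethoxyphenyl)propan-2-yl]carbamate F3. Bromination with NBS ortho to the side chain gives tert-butyl [(2S)-1-(2-bromo-3,5-dimethoxyphenyl)propan-2-yl]carbamate F4. Suzuki–Miyaura coupling of F1 with F4 (Pd(OAc)2, SPhos, K3PO4, toluene/water) gives tert-butyl {(2S)-1-[3,5-dimethoxy-2-(4,5-dimethoxy-7-methylnaphthalen-1-yl)phenyl]propan-2-yl}carbamate F5, and HCl in dioxane then gives amine 26.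

2. Step 9. The α-branched, weakly acidic phosphonate may olefinate the electron-rich, peri-hindered aldehyde only slowly, E selectivity may be incomplete, and more forcing base could cyclise the carbamate nitrogen onto the amide. The fallback olefinates with a cyclic, N–H-free phosphonate and opens the ring afterwards; it sets out from 11 and 9 and rejoins the route at 15. Sulfamidate 11 is opened with the sodium enolate of commercial triethyl phosphonoacetate to the N-sulfamate sodium salt F6. Aqueous 5 M HCl removes the sulfate and the Boc group to give ethyl (4S)-4-amino-2-(diethoxyphosphoryl)pentanoate F7, which on neutralisation and warming lactamises to diethyl [(5S)-5-methyl-2-oxopyrrolidin-3-yl]phosphonate F8. Boc2O/DMAP gives tert-butyl (5S)-3-(diethoxyphosphoryl)-5-methyl-2-oxopyrrolidine-1-carboxylate F9. Its sodium enolate (NaH, THF) olefinates aldehyde 9 to tert-butyl (3E,5S)-3-[(4,5-dimethoxy-7-methylnaphthalen-1-yl)methylidene]-5-methyl-2-oxopyrrolidine-1-carboxylate F10. MeMgBr at −78 °C opens the activated lactam carbonyl of F10 and gives enone 15 directly.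

3. Step 12. Claisen trifluoroacetylation of the cross-conjugated lithium enolate may stay incomplete, or a Boc group may migrate to the enolate, so that the diazo transfer stalls. The fallback introduces the diazo group by substitution on an α-bromo ketone; it sets out from 16 and rejoins the route at 18. Ketone 16 is converted with LiN(SiMe3)2/Me3SiCl at −78 °C into the trimethylsilyl enol ether F11, di-tert-butyl N-[(2S,4E)-5-(4,5-dimethoxy-7-methylnaphthalen-1-yl)-4-{1-[(trimethylsilyl)oxy]ethenyl}pent-4-en-2-yl]imidodicarbonate. NBS at −78 °C brominates F11 to the bromomethyl ketone F12, di-tert-butyl N-[(2S,4E)-4-(bromoacetyl)-5-(4,5-dimethoxy-7-methylnaphthalen-1-yl)pent-4-en-2-yl]imidodicarbonate. N,N'-ditosylhydrazine and DBU (THF, 0 °C) displace the bromide and eliminate two sulfinate groups to give diazo ketone 18.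

**Further compounds**

F1 | step 14 | (4,5-dimethoxy-7-methylnaphthalen-1-yl)boronic acid | Cc1cc(OC)c2c(OC)ccc(B(O)O)c2c1
F2 | step 14 | chloromagnesium N-(tert-butoxycarbonyl)-N-[(2S)-1-(3,5-dimethoxyphenyl)propan-2-yl]sulfamate | COc1cc(C[C@H](C)N(C(=O)OC(C)(C)C)S(=O)(=O)[O-])cc(OC)c1.[Mg+2].[Cl-]
F3 | step 14 | tert-butyl [(2S)-1-(3,5-dimethoxyphenyl)propan-2-yl]carbamate | COc1cc(C[C@H](C)NC(=O)OC(C)(C)C)cc(OC)c1
F4 | step 14 | tert-butyl [(2S)-1-(2-bromo-3,5-dimethoxyphenyl)propan-2-yl]carbamate | COc1cc(OC)c(Br)c(C[C@H](C)NC(=O)OC(C)(C)C)c1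
F5 | step 14 | tert-butyl {(2S)-1-[3,5-dimethoxy-2-(4,5-dimethoxy-7-methylnaphthalen-1-yl)phenyl]propan-2-yl}carbamate | C[C@@H](Cc1cc(OC)cc(OC)c1-c1ccc(OC)c2c(OC)cc(C)cc12)NC(=O)OC(C)(C)C
F6 | step 9 | sodium N-(tert-butoxycarbonyl)-N-[(2S)-4-(diethoxyphosphoryl)-5-ethoxy-5-oxopentan-2-yl]sulfamate | CCOC(=O)C(C[C@H](C)N(C(=O)OC(C)(C)C)S(=O)(=O)[O-])P(=O)(OCC)OCC.[Na+]
F7 | step 9 | ethyl (4S)-4-amino-2-(diethoxyphosphoryl)pentanoate | CCOC(=O)C(C[C@H](C)N)P(=O)(OCC)OCC
F8 | step 9 | diethyl [(5S)-5-methyl-2-oxopyrrolidin-3-yl]phosphonate | CCOP(=O)(OCC)C1C[C@H](C)NC1=O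
F9 | step 9 | tert-butyl (5S)-3-(diethoxyphosphoryl)-5-methyl-2-oxopyrrolidine-1-carboxylate | CCOP(=O)(OCC)C1C[C@H](C)N(C(=O)OC(C)(C)C)C1=O
F10 | step 9 | tert-butyl (3E,5S)-3-[(4,5-dimethoxy-7-methylnaphthalen-1-yl)methylidene]-5-methyl-2-oxopyrrolidine-1-carboxylate | O=C1/C(=C/c2ccc(OC)c3c(OC)cc(C)cc23)C[C@H](C)N1C(=O)OC(C)(C)C
F11 | step 12 | di-tert-butyl N-[(2S,4E)-5-(4,5-dimethoxy-7-methylnaphthalen-1-yl)-4-{1-[(trimethylsilyl)oxy]ethenyl}pent-4-en-2-yl]imidodicarbonate | C=C(O[Si](C)(C)C)/C(C[C@H](C)N(C(=O)OC(C)(C)C)C(=O)OC(C)(C)C)=C/c1ccc(OC)c2c(OC)cc(C)cc12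
F12 | step 12 | di-tert-butyl N-[(2S,4E)-4-(bromoacetyl)-5-(4,5-dimethoxy-7-methylnaphthalen-1-yl)pent-4-en-2-yl]imidodicarbonate | BrCC(=O)/C(C[C@H](C)N(C(=O)OC(C)(C)C)C(=O)OC(C)(C)C)=C/c1ccc(OC)c2c(OC)cc(C)cc12
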